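**Retrosynthetic overview**

1. Locants: ring A is the γ-pyranone (O1, C2–C6), the chain is C7–C12, and ring B is the cyclohexane C13–C18, with C13 carrying the chain. The last disconnection is the C8–C9 single bond in the middle of the triene. It gives iodoalkenyl pyranone 31 (C8–I) and terminal enyne 20 (C9≡C10–H). In the forward direction a one-pot syn-hydrostannation/Stille coupling makes C8–C9 and the E-C9=C10 alkene in the same flask, as the last step and without protecting groups.
2. Enabling feature: C9=C10 is the only unbranched CH=CH unit of the C7–C12 triene and sits on the fully substituted sp2 carbon C11. It is therefore the retron of a terminal alkyne whose free end C9 takes the metal. Ring B offers only tertiary hydroxyls (C15, C17) and non-allylic acetates (C16, C18), and ring A makes C8–I a vinylogous acyl iodide, so nothing else should react.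
3. Ring B is formed first (step 3). A catalytic enantioselective Diels–Alder reaction of silyloxydiene 5 with methyl acrylate sets C13/C14 cis. The four oxygens then go on the opposite face by substrate control: Rubottom oxidation (C15), Luche reduction (C16) and hydroxyl-directed dihydroxylation (C17/C18). The alkyne installed in step 6 passes through all of this unprotected.
4. Ring A is formed second (step 17): β-ketoester dianion aldol with (E)-3-iodo-2-methylpropenal, oxidation, lactonisation, and O-methylation at the lactone carbonyl oxygen. No ring is formed in the union.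

Key step: step 19

Convention: ring B is viewed with C13→C18 running clockwise; β points toward the viewer and α away. In the target the C13 chain and the CH3 groups at C14, C15 and C17 are α, and the oxygens at C15–C18 are β (13R,14S,15R,16R,17S,18S). The same locants are used for all precursors.

Assumption: the (R)-configured cationic oxazaborolidine is taken to expose the α-Re face of the bound acrylate, as in its known acrylate/butadiene cycloadditions. If a first run shows the opposite sense, the equally available (S)-catalyst is used and nothing else changes.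

**Route**

Step 1
Reactants: 1 pentan-3-one; 2 acetaldehyde
Product: 4 (E)-4-methylhex-4-en-3-one, via aldol adduct 3 (not isolated)
Conditions: 1 (3 equiv), KOH (10 mol %), MeOH/H2O, 0 °C, slow addition of 2; then p-TsOH·H2O (5 mol %), toluene, reflux, azeotropic removal of water
Reagents that add atoms: none
Why: Crossed aldol condensation in which the symmetrical ketone, kept in excess, is the enolate partner, and the equilibrating acid dehydration should give the more stable E (tiglate-type) enone.

Step 2
Reactants: 4 (E)-4-methylhex-4-en-3-one
Product: 5 triisopropyl{[(2Z,4E)-4-methylhexa-2,4-dien-3-yl]oxy}silane (future C14=C15–C16(OSi)=C17)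
Conditions: TIPSOTf (1.1 equiv), Et3N (1.5 equiv), CH2Cl2, 0 °C to rt
Reagents that add atoms: triisopropylsilyl trifluoromethanesulfonate, CC(C)[Si](C(C)C)(C(C)C)OS(=O)(=O)C(F)(F)F
Why: Soft enolisation of an ethyl ketone with a silyl triflate and an amine removes a proton from the only α-CH2 group and should give the Z silyl enol ether, so that both terminal methyls of the 2-silyloxydiene point outward in the s-cis form needed for cycloaddition.

Step 3
Reactants: 5 silyloxydiene; 6 methyl acrylate
Product: 7 methyl 2,3,5-trimethyl-4-(triisopropylsilyloxy)cyclohex-3-ene-1-carboxylate, CO2Me (C13), CH3 (C14) and CH3 (C17) all α (all cis)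
Conditions: (R)-3,3-diphenyl-1-(2-methylphenyl)tetrahydro-1H,3H-pyrrolo[1,2-c][1,3,2]oxazaborole (20 mol %), (CF3SO2)2NH (18 mol %), CH2Cl2, −78 to −40 °C
Reagents that add atoms: none
Why: Catalytic enantioselective Diels–Alder reaction with a proline-derived cationic oxazaborolidine: the silyloxy group on C16 makes C17 the most nucleophilic diene terminus, so C17 bonds to the acrylate CH2 (C18) and C14 to the ester-bearing C13 (para rule), the endo transition state places the ester cis to the two outward methyls of the diene, and the catalyst leaves only the α-Re face of the bound acrylate open, which fixes the absolute configuration of C13 and C14.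

Step 4
Reactants: 7 Diels–Alder adduct
Product: 8 2,3,5-trimethyl-4-(triisopropylsilyloxy)cyclohex-3-ene-1-carbaldehyde, CHO (C13) and the CH3 groups at C14 and C17 all α
Conditions: i-Bu2AlH (1.1 equiv), CH2Cl2, −78 °C; MeOH, then aq. potassium sodium tartrate
Reagents that add atoms: none
Why: Partial reduction of an ester, in which the tetrahedral aluminium hemiacetal of this α-branched ester should persist at −78 °C and release the aldehyde only on neutral work-up, leaving the silyl enol ether and the epimerisable C13 centre untouched.

Step 5
Reactants: 8 ring B aldehyde; 9 2-(triphenylphosphoranylidene)propanal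
Product: 10 (E)-2-methyl-3-[2,3,5-trimethyl-4-(triisopropylsilyloxy)cyclohex-3-en-1-yl]prop-2-enal, ring centres as in 8
Conditions: 9 (1.5 equiv), toluene, 80 °C
Reagents that add atoms: none
Why: Wittig olefination with a stabilised ylide, which is E-selective for the new C11=C12 bond and too weakly basic to epimerise C13.

Step 6
Reactants: 10 (E)-enal
Product: 11 (E)-enyne, triisopropyl{[2,3,6-trimethyl-4-((E)-2-methylbut-1-en-3-yn-1-yl)cyclohex-1-en-1-yl]oxy}silane, ring centres as in 8
Conditions: Me3SiCHN2 (1.3 equiv), LiN(i-Pr)2 (1.3 equiv), THF, −78 °C to rt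
Reagents that add atoms: (trimethylsilyl)diazomethane, C[Si](C)(C)C=[N+]=[N-]
Why: Colvin rearrangement, in which addition of the lithiated silyldiazomethane to the aldehyde, loss of silanolate and nitrogen and a 1,2-hydrogen shift of the alkylidene carbene turn CHO into C10≡C9–H at low temperature, without the methanol addition that troubles enals under diazophosphonate conditions and without touching C11=C12.

Step 7
Reactants: 11 (E)-enyne
Product: 13 C16 ketone, 4-[(E)-2-methylbut-1-en-3-yn-1-yl]-2,3,6-trimethyl-2-(triisopropylsilyloxy)cyclohexan-1-one (C15: OTIPS β and CH3 α; C13 chain, C14 CH3 and C17 CH3 α), via silyloxy epoxide 12 (not isolated)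
Conditions: mCPBA (1.05 equiv), NaHCO3, CH2Cl2, −20 to 0 °C
Reagents that add atoms: 3-chloroperoxybenzoic acid, OOC(=O)c1cccc(Cl)c1
Why: Rubottom oxidation, in which the peracid attacks the electron-rich tetrasubstituted silyl enol ether far faster than the enyne and from the β face because the substituents at C13, C14 and C17 all stand on the α face, and opening of 12 with 1,4-silyl shift gives the ketone and sets C15.

Step 8
Reactants: 13 C16 ketone
Product: 15 enone, 4-[(E)-2-methylbut-1-en-3-yn-1-yl]-2,5,6-trimethyl-6-(triisopropylsilyloxy)cyclohex-2-en-1-one (C16=O, C17=C18; C13, C14, C15 as in 13), via trimethylsilyl enol ether 14 (not isolated)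
Conditions: Me3SiOTf (1.5 equiv), Et3N (2.5 equiv), CH2Cl2, 0 °C to rt, concentrate; then 2-iodoxybenzoic acid (IBX, 1.5 equiv) premixed with 4-methoxypyridine N-oxide (1.5 equiv), DMSO, rt
Reagents that add atoms: trimethylsilyl trifluoromethanesulfonate, C[Si](C)(C)OS(=O)(=O)C(F)(F)F (its silicon stays only in 14)
Why: Soft enolisation can only go toward C17, the single enolisable position, and oxidation of the silyl enol ether by the IBX–N-oxide complex (a metal-free counterpart of the Saegusa–Ito oxidation, chosen because divalent palladium would attack the terminal alkyne) should remove a C18 hydrogen to give the endocyclic enone, the C17 centre being erased on purpose.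

Step 9
Reactants: 15 enone
Product: 16 allylic alcohol (C16 OH β, cis to the C15 OTIPS; C17=C18 kept)
Conditions: NaBH4 (1.2 equiv), CeCl3·7H2O (1.2 equiv), MeOH, −78 to −40 °C
Reagents that add atoms: none
Why: Luche 1,2-reduction, in which hydride should arrive axially from the α face, anti to the axial and very bulky β C15–OTIPS group next to the carbonyl, so that C16 receives a β (equatorial) hydroxyl while the alkyne and enyne alkene are inert.

Step 10
Reactants: 16 allylic alcohol
Product: 17 cis-diol (C15 OH β, C16 OH β; C17=C18)
Conditions: Bu4NF (1.5 equiv), THF, 0 °C to rt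
Reagents that add atoms: none
Why: Fluoride desilylation removes the silyl group, which would otherwise sit 1,3-diaxial to the incoming oxidant, and frees the C15 hydroxyl as a second directing group without affecting any stereocentre.

Step 11
Reactants: 17 cis-diol
Product: 19 all-cis tetrol (OH β at C15, C16, C17, C18), via osmate ester 18 (not isolated)
Conditions: OsO4 (1.05 equiv), TMEDA (1.1 equiv), CH2Cl2, −78 °C; then aq. Na2SO3, THF, 40 °C
Reagents that add atoms: osmium tetroxide, O=[Os](=O)(=O)=O; N,N,N',N'-tetramethylethylenediamine, CN(C)CCN(C)C (stays only in 18)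
Why: Hydroxyl-directed dihydroxylation, in which the OsO4·TMEDA complex is a hydrogen-bond acceptor and is delivered by the β hydroxyls at C16 (allylic) and C15 to the β face of C17=C18, which is also the face away from the α C13 chain and the axial α C14 methyl, so the syn addition sets C17 and C18 and leaves the undirected, less electron-rich enyne alone.

Step 12
Reactants: 19 tetrol
Product: 20 enyne diol diacetate (C16 OAc, C18 OAc, free tertiary OH at C15 and C17)
Conditions: Ac2O (3 equiv), pyridine, DMAP (10 mol %), CH2Cl2, 0 °C to rt
Reagents that add atoms: acetic anhydride, CC(=O)OC(C)=O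
Why: Chemoselective acylation, in which the two secondary equatorial hydroxyls are acetylated under nucleophilic catalysis whereas the two tertiary axial hydroxyls are too hindered to react at room temperature, which gives the acetylation pattern of the target directly.

Step 13
Reactants: 21 prop-2-yn-1-ol
Product: 23 (E)-3-iodo-2-methylprop-2-en-1-ol, via alkenylalane 22 (not isolated)
Conditions: Me3Al (3 equiv), Cp2ZrCl2 (25 mol %), CH2Cl2, 0 °C to rt; then I2 (1.2 equiv), THF, −30 °C; aq. K2CO3
Reagents that add atoms: trimethylaluminium, C[Al](C)C; iodine, II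
Why: Zirconium-catalysed carboalumination (Negishi carboalumination) adds CH3 and Al syn across the alkyne with aluminium on the terminal carbon, and iodinolysis with retention should give the E iodoalkene that later becomes C7=C8.

Step 14
Reactants: 23 (E)-3-iodo-2-methylprop-2-en-1-ol
Product: 24 (E)-3-iodo-2-methylprop-2-enal
Conditions: MnO2 (15 equiv), CH2Cl2, rt, dark
Reagents that add atoms: none
Why: Selective oxidation of an allylic alcohol on MnO2 under neutral conditions, which keeps the alkene geometry and the C–I bond.

Step 15
Reactants: 25 methyl 2-methyl-3-oxopentanoate; 24 (E)-3-iodo-2-methylprop-2-enal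
Product: 27 methyl (E)-5-hydroxy-7-iodo-2,4,6-trimethyl-3-oxohept-6-enoate (diastereomer mixture), via ketoester dianion 26 (not isolated)
Conditions: 25, NaH (1.1 equiv), THF, 0 °C; n-BuLi (1.05 equiv), 0 °C; then 24, −78 °C; aq. NH4Cl
Reagents that add atoms: sodium hydride, [Na+].[H-]; n-butyllithium, [Li]CCCC (the metal ions stay only in 26)
Why: Aldol addition of a β-ketoester dianion, which reacts at its more basic γ-carbon and adds 1,2 to the enal at low temperature, the three new stereocentres being irrelevant because steps 16 and 17 erase them.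

Step 16
Reactants: 27 aldol product
Product: 28 methyl (E)-7-iodo-2,4,6-trimethyl-3,5-dioxohept-6-enoate
Conditions: 1,1,1-triacetoxy-1,1-dihydro-1,2-benziodoxol-3(1H)-one (DMP, 1.3 equiv), CH2Cl2, 0 °C to rt
Reagents that add atoms: none
Why: Dess–Martin oxidation of the allylic alcohol under nearly neutral conditions gives the triketide without disturbing the iodoalkene.

Step 17
Reactants: 28 triketide
Product: 29 4-hydroxy-6-[(E)-1-iodoprop-1-en-2-yl]-3,5-dimethyl-2H-pyran-2-one
Conditions: DBU (1.2 equiv), toluene, 60 °C; then 1 M HCl wash
Reagents that add atoms: none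
Why: Base-induced lactonisation (6-exo-trig O-acylation) of a 3,5-dioxoester, in which the enolate oxygen of the side-chain ketone attacks the methyl ester and expels methoxide irreversibly to close ring A, while delocalisation of the diketonate lowers the acceptor character of the iodoenone.

Step 18
Reactants: 29 hydroxypyranone
Product: 31 6-[(E)-1-iodoprop-1-en-2-yl]-2-methoxy-3,5-dimethyl-4H-pyran-4-one, via pyrylium triflate 30 (not isolated)
Conditions: MeOTf (1.5 equiv), CH2Cl2, rt; then sat. aq. NaHCO3
Reagents that add atoms: methyl trifluoromethanesulfonate, COS(=O)(=O)C(F)(F)F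
Why: Regioselective O-alkylation, in which a hard methylating agent attacks the most basic site, the lactone carbonyl oxygen, to give the 2-methoxy-4-hydroxypyrylium salt, whose deprotonation should give the α-methoxy-γ-pyranone and not the isomeric 4-methoxy-2-pyranone.

Step 19
Reactants: 20 enyne diol diacetate; 31 iodoalkenyl pyranone
Product: 33 amaurone B, via dienylstannane 32 (not isolated)
Conditions: 20, Pd2(dba)3 (2.5 mol %), PCy3·HBF4 (10 mol %), i-Pr2NEt (20 mol %), Bu3SnH (1.05 equiv, slow addition), THF, 0 °C, dark; then 31 (1.0 equiv), Pd(PPh3)4 (5 mol %), CuI (20 mol %), CsF (2 equiv), DMF, rt, dark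
Reagents that add atoms: tributyltin hydride, CCCC[SnH](CCCC)CCCC (its tin stays only in 32; only its hydrogen, on C10, stays in 33)
Why: Zerovalent palladium inserts into the Sn–H bond and the terminal alkyne C9≡C10 of 20 inserts syn, so that reductive elimination gives the E-dienylstannane 32, the bulky PCy3 ligand and the fully substituted C11 next to C10 sending tin to the terminal carbon C9. Addition of 31 then starts the Stille cycle in the same flask: oxidative addition of the electron-poor C8–I bond (C8 ends a vinylogous ester running through C7=C8, C6=C5 and C4=O), fluoride- and copper-assisted transfer of the dienyl group from tin to palladium, and reductive elimination that forms C8–C9 with retention at both alkenes. The closest known reaction type is the one-pot palladium-catalysed hydrostannation/Stille coupling of terminal alkynes with alkenyl halides used for conjugated dienes and trienes. No ring is closed and no stereocentre is formed; what is created is the E-C9=C10 double bond (controlled by the syn addition) and with it the complete E,E,E-triene, the geometries of C7=C8 and C11=C12 being carried over from 31 and 20. The step needs regioselectivity (tin on C9, secured by ligand bulk and C11 branching), chemoselectivity (only the alkyne reacts, since C11=C12 is trisubstituted, the C15 and C17 hydroxyls are tertiary and neither acetate is allylic, so no π-allyl complex can form) and the right order of addition (31 enters only after all Sn–H is consumed, which prevents reduction of the C8–I bond). Because all functional groups of both halves are tolerated, the union is the last step and needs no protecting group.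

**Compound list**

1 | pentan-3-one | CCC(=O)CC | starting material
2 | acetaldehyde | CC=O | starting material
3 | 5-hydroxy-4-methylhexan-3-one (aldol adduct, diastereomer mixture) | CCC(=O)C(C)C(C)O | intermediate
4 | (E)-4-methylhex-4-en-3-one | CCC(=O)/C(C)=C/C | intermediate
5 | triisopropyl{[(2Z,4E)-4-methylhexa-2,4-dien-3-yl]oxy}silane | C/C=C(C)/C(O[Si](C(C)C)(C(C)C)C(C)C)=C/C | intermediate
6 | methyl acrylate | C=CC(=O)OC | starting material
7 | Diels–Alder adduct, methyl 2,3,5-trimethyl-4-(triisopropylsilyloxy)cyclohex-3-ene-1-carboxylate, all three sp3 substituents α | COC(=O)[C@@H]1[C@H](C)C(C)=C(O[Si](C(C)C)(C(C)C)C(C)C)[C@H](C)C1 | intermediate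
8 | ring B carbaldehyde (CHO at C13 α) | O=C[C@@H]1[C@H](C)C(C)=C(O[Si](C(C)C)(C(C)C)C(C)C)[C@H](C)C1 | intermediate
9 | 2-(triphenylphosphoranylidene)propanal | CC(C=O)=P(c1ccccc1)(c1ccccc1)c1ccccc1 | starting material
10 | (E)-enal (C10 aldehyde, C11=C12 E) | O=C/C(C)=C/[C@@H]1[C@H](C)C(C)=C(O[Si](C(C)C)(C(C)C)C(C)C)[C@H](C)C1 | intermediate
11 | (E)-enyne silyl enol ether | C#C/C(C)=C/[C@@H]1[C@H](C)C(C)=C(O[Si](C(C)C)(C(C)C)C(C)C)[C@H](C)C1 | intermediate
12 | β-face silyloxy epoxide (C15–C16) | C#C/C(C)=C/[C@@H]1[C@H](C)[C@@]2(C)O[C@@]2(O[Si](C(C)C)(C(C)C)C(C)C)[C@H](C)C1 | intermediate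
13 | C16 ketone with C15 OTIPS β | C#C/C(C)=C/[C@@H]1[C@H](C)[C@@](C)(O[Si](C(C)C)(C(C)C)C(C)C)C(=O)[C@H](C)C1 | intermediate
14 | C16/C17 trimethylsilyl enol ether | C#C/C(C)=C/[C@@H]1[C@H](C)[C@@](C)(O[Si](C(C)C)(C(C)C)C(C)C)C(O[Si](C)(C)C)=C(C)C1 | intermediate
15 | enone (C16=O, C17=C18) | C#C/C(C)=C/[C@@H]1[C@H](C)[C@@](C)(O[Si](C(C)C)(C(C)C)C(C)C)C(=O)C(C)=C1 | intermediate
16 | allylic alcohol (C16 OH β) | C#C/C(C)=C/[C@@H]1[C@H](C)[C@@](C)(O[Si](C(C)C)(C(C)C)C(C)C)[C@@H](O)C(C)=C1 | intermediate
17 | cis-diol (C15, C16 OH β) | C#C/C(C)=C/[C@@H]1[C@H](C)[C@@](C)(O)[C@@H](O)C(C)=C1 | intermediate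
18 | C17/C18 β-osmate ester of hexavalent osmium, TMEDA adduct | C#C/C(C)=C/[C@@H]1[C@H](C)[C@@](C)(O)[C@@H](O)[C@@]2(C)O[Os](=O)(=O)O[C@@H]12.CN(C)CCN(C)C | intermediate
19 | all-cis tetrol | C#C/C(C)=C/[C@@H]1[C@H](C)[C@@](C)(O)[C@@H](O)[C@@](C)(O)[C@H]1O | intermediate
20 | enyne diol diacetate | C#C/C(C)=C/[C@@H]1[C@H](C)[C@@](C)(O)[C@@H](OC(C)=O)[C@@](C)(O)[C@H]1OC(C)=O | intermediate
21 | prop-2-yn-1-ol | C#CCO | starting material
22 | (E)-alkenylalane aluminium alkoxide | C[Al](C)OC/C(C)=C/[Al](C)C | intermediate
23 | (E)-3-iodo-2-methylprop-2-en-1-ol | OC/C(C)=C/I | intermediate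
24 | (E)-3-iodo-2-methylprop-2-enal | O=C/C(C)=C/I | intermediate
25 | methyl 2-methyl-3-oxopentanoate | CCC(=O)C(C)C(=O)OC | starting material
26 | sodium lithium dianion of 25 | CC=C([O-])C(C)=C([O-])OC.[Na+].[Li+] | intermediate
27 | methyl (E)-5-hydroxy-7-iodo-2,4,6-trimethyl-3-oxohept-6-enoate (diastereomer mixture) | COC(=O)C(C)C(=O)C(C)C(O)/C(C)=C/I | intermediate
28 | methyl (E)-7-iodo-2,4,6-trimethyl-3,5-dioxohept-6-enoate | COC(=O)C(C)C(=O)C(C)C(=O)/C(C)=C/I | intermediate
29 | 4-hydroxy-6-[(E)-1-iodoprop-1-en-2-yl]-3,5-dimethyl-2H-pyran-2-one | Cc1c(O)c(C)c(/C(C)=C/I)oc1=O | intermediate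
30 | 4-hydroxy-2-methoxypyrylium triflate | COc1[o+]c(/C(C)=C/I)c(C)c(O)c1C.[O-]S(=O)(=O)C(F)(F)F | intermediate
31 | 6-[(E)-1-iodoprop-1-en-2-yl]-2-methoxy-3,5-dimethyl-4H-pyran-4-one | COc1oc(/C(C)=C/I)c(C)c(=O)c1C | intermediate
32 | (9E,11E)-dienylstannane (Bu3Sn on C9) | CCCC[Sn](CCCC)(CCCC)/C=C/C(C)=C/[C@@H]1[C@H](C)[C@@](C)(O)[C@@H](OC(C)=O)[C@@](C)(O)[C@H]1OC(C)=O | intermediate
33 | amaurone B | COc1oc(/C(C)=C/C=C/C(C)=C/[C@@H]2[C@H](C)[C@@](C)(O)[C@@H](OC(C)=O)[C@@](C)(O)[C@H]2OC(C)=O)c(C)c(=O)c1C | target

**Step count and risks**

Total step count: 19. Longest linear sequence: 13 (steps 1–12 and 19).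

Steps most likely to fail:

1. **Step 19.**
   - Risk: conjugation of the alkyne with C11=C12 may send part of the tin to the internal carbon C10. The acid-sensitive dienylstannane may lose tin before it couples. Left-over tin hydride may reduce the C8–I bond.
   - Fallback: it sets out from 20 and comes back at 33. Ligand-controlled hydrostannation is replaced by sterically controlled hydroboration, and the nucleophile is isolated. Pinacolborane (3.5 equiv; the excess covers the two hydroxyls, whose borate esters fall off on aqueous work-up) with Cy2BH (10 mol %) in THF at room temperature should put boron on C9. This gives the pinacol (9E,11E)-dienylboronate F1, which is purified. F1 is then joined to 31 by Suzuki–Miyaura coupling (Pd(dppf)Cl2, aqueous K3PO4, THF, room temperature, dark) to give 33.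

2. **Step 3.**
   - Risk: the fourfold substituted diene may react slowly. The strongly acidic catalyst may cleave the silyl enol ether or divert the reaction into an open-chain Mukaiyama–Michael pathway. Facial or endo/exo selectivity may be poor.
   - Fallback: it sets out from 5 and comes back at 8, and it replaces catalyst control by a covalently bound auxiliary. Commercial (R)-4-benzyloxazolidin-2-one is acylated (n-BuLi, acryloyl chloride, THF, −78 °C) to the N-acryloyl imide F2. The Et2AlCl-promoted Diels–Alder reaction of F2 with 5 (CH2Cl2, −78 °C) goes through the chelated s-cis imide, whose benzyl group blocks the α-Si face. It should give the imide adduct F3, whose diastereomers can be separated by crystallisation or chromatography. LiBH4 (Et2O, H2O, 0 °C) releases the auxiliary and gives the primary alcohol F4. Dess–Martin oxidation of F4 (pyridine-buffered) gives 8.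

3. **Step 17.**
   - Risk: the other enolate oxygen of the diketonate may add to the iodine-bearing alkene carbon and expel iodide (six-membered addition–elimination) faster than the lactone closes. That would consume the C–I bond needed in step 19.
   - Fallback: it sets out from 25 and 24 and comes back at 29. It masks that oxygen in a temporary ring and closes ring A without base.
     - Cold saponification of 25 (LiOH, THF/H2O, 0 °C) gives 2-methyl-3-oxopentanoic acid F5.
     - F5 is condensed at once with acetone (Ac2O, H2SO4, 0 °C) to 6-ethyl-2,2,5-trimethyl-4H-1,3-dioxin-4-one F6.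
     - LiN(i-Pr)2 and then 24 (THF, −78 °C) give the vinylogous aldol product F7.
     - Dess–Martin oxidation gives the ketone F8.
     - Heating in toluene (110 °C) causes a retro-[4+2] loss of acetone to the acylketene F9, which is trapped at once by the enol of the side-chain ketone to give 29.

**Further compounds**

F1 | step 19 | pinacol (9E,11E)-dienylboronate of ring B diol diacetate | CC1(C)OB(/C=C/C(C)=C/[C@@H]2[C@H](C)[C@@](C)(O)[C@@H](OC(C)=O)[C@@](C)(O)[C@H]2OC(C)=O)OC1(C)C
F2 | step 3 | (R)-3-acryloyl-4-benzyloxazolidin-2-one | C=CC(=O)N1C(=O)OC[C@H]1Cc1ccccc1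
F3 | step 3 | imide Diels–Alder adduct (ring B centres as in 7) | O=C([C@@H]1[C@H](C)C(C)=C(O[Si](C(C)C)(C(C)C)C(C)C)[C@H](C)C1)N1C(=O)OC[C@H]1Cc1ccccc1
F4 | step 3 | [2,3,5-trimethyl-4-(triisopropylsilyloxy)cyclohex-3-en-1-yl]methanol (ring B centres as in 7) | OC[C@@H]1[C@H](C)C(C)=C(O[Si](C(C)C)(C(C)C)C(C)C)[C@H](C)C1
F5 | step 17 | 2-methyl-3-oxopentanoic acid | CCC(=O)C(C)C(=O)O
F6 | step 17 | 6-ethyl-2,2,5-trimethyl-4H-1,3-dioxin-4-one | CCC1=C(C)C(=O)OC(C)(C)O1
F7 | step 17 | 6-[(E)-3-hydroxy-5-iodo-4-methylpent-4-en-2-yl]-2,2,5-trimethyl-4H-1,3-dioxin-4-one (diastereomer mixture) | CC(C(O)/C(C)=C/I)C1=C(C)C(=O)OC(C)(C)O1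
F8 | step 17 | 6-[(E)-5-iodo-4-methyl-3-oxopent-4-en-2-yl]-2,2,5-trimethyl-4H-1,3-dioxin-4-one | CC(C(=O)/C(C)=C/I)C1=C(C)C(=O)OC(C)(C)O1
F9 | step 17 | (E)-7-iodo-2,4,6-trimethylhepta-1,6-diene-1,3,5-trione (acylketene) | CC(C(=O)/C(C)=C/I)C(=O)C(C)=C=O
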